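The pyran ring is cut at C4–C4a and O1–C2, so the chroman falls apart into 2,3-dimethoxyhydroquinone and a 2-arylacrolein. The feature exploited is that ring A (C4a to C8a, with O1 and the C6 hydroxyl) is this hydroquinone tied back through one oxygen: its two ortho CH/OH pairs are equivalent, so whichever pair reacts supplies C4a and O1 and the untouched OH ends up at C6. One amine-catalysed operation forges C4–C4a, sets C3 by enantioselective protonation and closes O1–C2 as a lactol. The acrolein carries ring B as a dibenzyl-protected hydroquinone and is released from a storable diethyl acetal; one hydroquinone feeds both halves.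

Key step: step 6

Assumption: the sense of induction of the amine catalyst in step 6 cannot be predicted with certainty; the diamine is to be used as the enantiomer that gives the 3S lactol in a pilot run.

Step 1
Reactants: 1 2,3-dimethoxy-1,4-benzoquinone
Product: 2 2,3-dimethoxybenzene-1,4-diol
Conditions: H2 (1 atm), Pd/C (5 mol%), EtOAc, rt; filtered and kept under Ar
Reagents that add atoms: none
Why: Catalytic hydrogenation of a quinone to its hydroquinone is fast and leaves no reagent residue in the air-sensitive diol, which later serves both as the source of ring B and as the nucleophile that becomes ring A.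

Step 2
Reactants: 2 2,3-dimethoxybenzene-1,4-diol; 3 benzyl bromide
Product: 4 1,4-bis(benzyloxy)-2,3-dimethoxybenzene
Conditions: BnBr (2.3 equiv), K2CO3, DMF (degassed), 50 °C, Ar
Reagents that add atoms: benzyl bromide (3), BrCc1ccccc1
Why: Williamson etherification of both phenoxides should proceed cleanly, and benzyl is chosen because it survives organometallic, acidic, hydride and Mitsunobu conditions and is removed at the end without acid or oxidant.

Step 3
Reactants: 4 1,4-bis(benzyloxy)-2,3-dimethoxybenzene
Product: 5 1,4-bis(benzyloxy)-5-bromo-2,3-dimethoxybenzene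
Conditions: NBS (1.0 equiv), MeCN, 0 °C to rt, dark
Reagents that add atoms: N-bromosuccinimide, O=C1CCC(=O)N1Br
Why: Electrophilic aromatic bromination of a tetraalkoxybenzene is fast in a polar solvent, the two free ring positions are equivalent, and one equivalent of NBS should stop at the monobromide.

Step 4
Reactants: 5 1,4-bis(benzyloxy)-5-bromo-2,3-dimethoxybenzene; 6 2-bromo-3,3-diethoxyprop-1-ene
Product: 9 1,4-bis(benzyloxy)-5-(3,3-diethoxyprop-1-en-2-yl)-2,3-dimethoxybenzene, via aryllithium 7 (not isolated), via arylzinc chloride 8 (not isolated)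
Conditions: n-BuLi, THF, −78 °C; ZnCl2, −78 °C to rt; 6, Pd(PPh3)4 (5 mol%), 50 °C; NaHCO3 work-up, Et3N-deactivated SiO2
Reagents that add atoms: 2-bromo-3,3-diethoxyprop-1-ene (6), C=C(Br)C(OCC)OCC; n-butyllithium, [Li]CCCC (lithium of 7 only); ZnCl2, Cl[Zn]Cl (zinc and chlorine of 8 only)
Why: Bromine–lithium exchange at −78 °C outruns benzylic deprotonation, transmetalation gives an arylzinc that tolerates acetal and benzyl ethers, and Negishi coupling with a 1,1-disubstituted vinyl bromide installs the masked acrolein unit in one operation without ozone or a labile arylacetaldehyde.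

Step 5
Reactants: 9 1,4-bis(benzyloxy)-5-(3,3-diethoxyprop-1-en-2-yl)-2,3-dimethoxybenzene
Product: 10 2-[2,5-bis(benzyloxy)-3,4-dimethoxyphenyl]prop-2-enal
Conditions: 1 M aq. HCl, THF, 0 °C to rt; used the same day
Reagents that add atoms: water, O
Why: Acid-catalysed hydrolysis of an allylic diethyl acetal is fast under conditions that leave aryl benzyl ethers alone, so the dimerisation-prone 2-arylacrolein is set free only when it is needed.

Step 6
Reactants: 10 2-[2,5-bis(benzyloxy)-3,4-dimethoxyphenyl]prop-2-enal; 2 2,3-dimethoxybenzene-1,4-diol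
Product: 12 (3S)-3-[2,5-bis(benzyloxy)-3,4-dimethoxyphenyl]-7,8-dimethoxychroman-2,6-diol as both C2 anomers, via hydroxy-aldehyde 11 (not isolated)
Conditions: 2 (2.5 equiv), N1,N1-diethyl-3,3-dimethylbutane-1,2-diamine·TfOH (20 mol%, the antipode that furnishes the 3S lactol), CHCl3 (degassed), 0 °C, Ar; short SiO2 plug, taken on at once
Reagents that add atoms: none
Why: Proposed new method: the primary amine of the catalyst condenses with enal 10 to an iminium ion, the hydroquinone adds through the carbon ortho to one OH and para to a methoxy group to the methylene terminus (C4–C4a), the α-aryl enamine so formed is protonated at C3 by the adjacent ammonium N–H of the catalyst, and hydrolysis releases hydroxy-aldehyde 11. The closest known reaction types are the amine-catalysed Friedel–Crafts addition/hemiacetalisation of electron-rich phenols with enals to chroman-2-ols and the primary–tertiary diamine-catalysed conjugate addition/enantioselective enamine protonation of α-substituted acroleins; their combination on a hydroquinone and a 2-arylacrolein is the untested element. The pyran ring closes by reversible 6-exo-trig attack of the neighbouring phenolic oxygen on the aldehyde carbon (O1–C2), giving both anomers. C3 is set under catalyst control by intramolecular proton delivery to one face of the enamine, there being no other stereocentre in either partner, and C2 needs no control because it is reduced in step 7. The step needs C- over O-alkylation (the oxa-Michael adduct can revert, the C-adduct cannot), a single annulation (the excess of 2 and the crowding of C5 once C4a is substituted should secure this) and configurational stability at C3 (the lactol keeps the aldehyde away from the amine); positional selectivity is no issue because the two ortho CH/OH pairs of 2 are equivalent.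

Step 7
Reactants: 12 (3S)-3-[2,5-bis(benzyloxy)-3,4-dimethoxyphenyl]-7,8-dimethoxychroman-2,6-diol
Product: 13 (2S)-2-[2,5-bis(benzyloxy)-3,4-dimethoxyphenyl]-3-(2,5-dihydroxy-3,4-dimethoxyphenyl)propan-1-ol
Conditions: NaBH4 (3 equiv), EtOH–THF, −20 to 0 °C, Ar; degassed aq. NH4Cl
Reagents that add atoms: none
Why: Borohydride reduction of a lactol takes place on its open hydroxy-aldehyde tautomer (compound 11, in ring–chain equilibrium with 12), which at low temperature is reduced faster than it enolises, so the configuration at the α-aryl carbon should be carried over unchanged.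

Step 8
Reactants: 13 (2S)-2-[2,5-bis(benzyloxy)-3,4-dimethoxyphenyl]-3-(2,5-dihydroxy-3,4-dimethoxyphenyl)propan-1-ol
Product: 14 (3S)-3-[2,5-bis(benzyloxy)-3,4-dimethoxyphenyl]-7,8-dimethoxychroman-6-ol
Conditions: PPh3, DIAD (betaine pre-formed at 0 °C), THF (0.02 M), 0 °C to rt, Ar
Reagents that add atoms: none
Why: In this intramolecular Mitsunobu etherification the primary alcohol is activated as its alkoxyphosphonium ion and displaced 6-exo-tet by the ortho phenoxide, while the para hydroxyl cannot reach the electrophile within the molecule and the stereocentre, one carbon away, is not touched.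

Step 9
Reactants: 14 (3S)-3-[2,5-bis(benzyloxy)-3,4-dimethoxyphenyl]-7,8-dimethoxychroman-6-ol
Product: 16 5-[(3S)-6-hydroxy-7,8-dimethoxychroman-3-yl]-2,3-dimethoxy-1,4-benzoquinone (target), via hydroquinone 15 (not isolated)
Conditions: H2 (1 atm), Pd/C, EtOAc–MeOH, rt; N2 purge, filter; then air (O2), SiO2, EtOAc, rt
Reagents that add atoms: none
Why: Hydrogenolysis of the two aryl benzyl ethers (the chroman has no benzylic C–O bond) unmasks the ring B hydroquinone, which is a much stronger reductant than the ring A mono-phenol and should therefore be the only site dehydrogenated by air to the 1,4-quinone.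

Compound list
1 | 2,3-dimethoxy-1,4-benzoquinone | COC1=C(OC)C(=O)C=CC1=O | starting material
2 | 2,3-dimethoxybenzene-1,4-diol | COc1c(O)ccc(O)c1OC | intermediate
3 | benzyl bromide | BrCc1ccccc1 | starting material
4 | 1,4-bis(benzyloxy)-2,3-dimethoxybenzene | COc1c(OCc2ccccc2)ccc(OCc2ccccc2)c1OC | intermediate
5 | 1,4-bis(benzyloxy)-5-bromo-2,3-dimethoxybenzene | COc1c(OC)c(OCc2ccccc2)cc(Br)c1OCc1ccccc1 | intermediate
6 | 2-bromo-3,3-diethoxyprop-1-ene (2-bromoacrolein diethyl acetal) | C=C(Br)C(OCC)OCC | starting material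
7 | [2,5-bis(benzyloxy)-3,4-dimethoxyphenyl]lithium | [Li]c1cc(OCc2ccccc2)c(OC)c(OC)c1OCc1ccccc1 | intermediate (not isolated)
8 | [2,5-bis(benzyloxy)-3,4-dimethoxyphenyl]zinc chloride | Cl[Zn]c1cc(OCc2ccccc2)c(OC)c(OC)c1OCc1ccccc1 | intermediate (not isolated)
9 | 1,4-bis(benzyloxy)-5-(3,3-diethoxyprop-1-en-2-yl)-2,3-dimethoxybenzene | C=C(C(OCC)OCC)c1cc(OCc2ccccc2)c(OC)c(OC)c1OCc1ccccc1 | intermediate
10 | 2-[2,5-bis(benzyloxy)-3,4-dimethoxyphenyl]prop-2-enal | C=C(C=O)c1cc(OCc2ccccc2)c(OC)c(OC)c1OCc1ccccc1 | intermediate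
11 | (2S)-2-[2,5-bis(benzyloxy)-3,4-dimethoxyphenyl]-3-(2,5-dihydroxy-3,4-dimethoxyphenyl)propanal | O=C[C@@H](Cc1cc(O)c(OC)c(OC)c1O)c1cc(OCc2ccccc2)c(OC)c(OC)c1OCc1ccccc1 | intermediate (not isolated)
12 | (3S)-3-[2,5-bis(benzyloxy)-3,4-dimethoxyphenyl]-7,8-dimethoxychroman-2,6-diol (both C2 anomers) | COc1c(OC)c(OCc2ccccc2)cc([C@H]2C(O)Oc3c(cc(O)c(OC)c3OC)C2)c1OCc1ccccc1 | intermediate
13 | (2S)-2-[2,5-bis(benzyloxy)-3,4-dimethoxyphenyl]-3-(2,5-dihydroxy-3,4-dimethoxyphenyl)propan-1-ol | OC[C@@H](Cc1cc(O)c(OC)c(OC)c1O)c1cc(OCc2ccccc2)c(OC)c(OC)c1OCc1ccccc1 | intermediate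
14 | (3S)-3-[2,5-bis(benzyloxy)-3,4-dimethoxyphenyl]-7,8-dimethoxychroman-6-ol | COc1c(OC)c(OCc2ccccc2)cc([C@H]2COc3c(cc(O)c(OC)c3OC)C2)c1OCc1ccccc1 | intermediate
15 | 2-[(3S)-6-hydroxy-7,8-dimethoxychroman-3-yl]-5,6-dimethoxybenzene-1,4-diol | COc1c(OC)c(O)cc([C@H]2COc3c(cc(O)c(OC)c3OC)C2)c1O | intermediate (not isolated)
16 | 5-[(3S)-6-hydroxy-7,8-dimethoxychroman-3-yl]-2,3-dimethoxycyclohexa-2,5-diene-1,4-dione | COC1=C(OC)C(=O)C([C@H]2COc3c(cc(O)c(OC)c3OC)C2)=CC1=O | target

Total step count: 9. Longest linear sequence: 9 steps (1, 2, 4, 5, 9, 10, 12, 13, 14, 16; compound 2 re-enters at step 6).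

Steps most likely to fail

Step 6. The protonation of the α-aryl enamine may discriminate poorly between the two faces. C3 may also erode if the open aldehyde re-condenses with the amine before lactol closure, and O-addition or a second annulation at C5 may compete. The fallback uses known chemistry and sets C3 by an Evans alkylation; it sets out from bromide 5 and hydroquinone 2 and comes back at triol 13. For the ring B half, Pd-catalysed coupling of 5 with the Reformatsky reagent BrZnCH2CO2tBu (Pd2(dba)3, P(t-Bu)3, THF) should give tert-butyl [2,5-bis(benzyloxy)-3,4-dimethoxyphenyl]acetate F1. TFA in CH2Cl2 at 0 °C then frees [2,5-bis(benzyloxy)-3,4-dimethoxyphenyl]acetic acid F2, and PivCl/Et3N followed by lithiated (4S)-4-benzyl-1,3-oxazolidin-2-one gives (4S)-4-benzyl-3-{[2,5-bis(benzyloxy)-3,4-dimethoxyphenyl]acetyl}-1,3-oxazolidin-2-one F3. For the ring A half, MOMCl/i-Pr2NEt converts 2 into 2,3-dimethoxy-1,4-bis(methoxymethoxy)benzene F4; directed ortho-lithiation (n-BuLi, TMEDA, THF, 0 °C) and a paraformaldehyde quench give [3,4-dimethoxy-2,5-bis(methoxymethoxy)phenyl]methanol F5, which PPh3/CBr4 turns into 1-(bromomethyl)-3,4-dimethoxy-2,5-bis(methoxymethoxy)benzene F6. The two halves are joined by alkylating the sodium enolate of F3 (NaHMDS, THF, −78 °C) with F6 on the face away from the auxiliary benzyl group, which should give (4S)-4-benzyl-3-{(2S)-2-[2,5-bis(benzyloxy)-3,4-dimethoxyphenyl]-3-[3,4-dimethoxy-2,5-bis(methoxymethoxy)phenyl]propanoyl}-1,3-oxazolidin-2-one F7. LiBH4 (THF–MeOH, 0 °C) cleaves the auxiliary to give (2S)-2-[2,5-bis(benzyloxy)-3,4-dimethoxyphenyl]-3-[3,4-dimethoxy-2,5-bis(methoxymethoxy)phenyl]propan-1-ol F8, and HCl in MeOH under argon removes both MOM groups and delivers 13, from which steps 8 and 9 follow unchanged.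

Step 8. The azodicarboxylate may dehydrogenate the electron-rich hydroquinone, or the distal phenol may react intermolecularly to give oligomeric ethers. The fallback sets out from lactol 12 and comes back at chroman 14, replacing steps 7 and 8. Ionic hydrogenation with Et3SiH and BF3·OEt2 in CH2Cl2 at −78 °C reduces the oxocarbenium ion of the lactol directly, so the hydroquinone is never exposed, and the low temperature is meant to suppress loss of the C3 proton from the cation. No new compound arises (F0).

Step 4. The ortho-benzyloxy aryllithium may undergo benzylic deprotonation or Wittig rearrangement before transmetalation, or the hindered arylzinc may couple sluggishly. The fallback sets out from bromide 5 and comes back at acrolein 10, bypassing 9; it builds the three-carbon unit stepwise without an aryllithium. Stille coupling of 5 with allyltributylstannane (Pd(PPh3)4, toluene, 100 °C) gives 1,4-bis(benzyloxy)-2,3-dimethoxy-5-(prop-2-en-1-yl)benzene F9, Lemieux–Johnson cleavage (OsO4 cat., NaIO4, 2,6-lutidine, dioxane–H2O) gives [2,5-bis(benzyloxy)-3,4-dimethoxyphenyl]acetaldehyde F10, and amine-catalysed α-methylenation of F10 (37% aq. CH2O, pyrrolidine and propionic acid 10 mol% each, i-PrOH, 45 °C) delivers 10.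

Further compounds
F1 | step 6 | tert-butyl [2,5-bis(benzyloxy)-3,4-dimethoxyphenyl]acetate | CC(C)(C)OC(=O)Cc1cc(OCc2ccccc2)c(OC)c(OC)c1OCc1ccccc1
F2 | step 6 | [2,5-bis(benzyloxy)-3,4-dimethoxyphenyl]acetic acid | OC(=O)Cc1cc(OCc2ccccc2)c(OC)c(OC)c1OCc1ccccc1
F3 | step 6 | (4S)-4-benzyl-3-{[2,5-bis(benzyloxy)-3,4-dimethoxyphenyl]acetyl}-1,3-oxazolidin-2-one | O=C(Cc1cc(OCc2ccccc2)c(OC)c(OC)c1OCc1ccccc1)N1C(=O)OC[C@@H]1Cc1ccccc1
F4 | step 6 | 2,3-dimethoxy-1,4-bis(methoxymethoxy)benzene | COCOc1ccc(OCOC)c(OC)c1OC
F5 | step 6 | [3,4-dimethoxy-2,5-bis(methoxymethoxy)phenyl]methanol | OCc1cc(OCOC)c(OC)c(OC)c1OCOC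
F6 | step 6 | 1-(bromomethyl)-3,4-dimethoxy-2,5-bis(methoxymethoxy)benzene | BrCc1cc(OCOC)c(OC)c(OC)c1OCOC
F7 | step 6 | (4S)-4-benzyl-3-{(2S)-2-[2,5-bis(benzyloxy)-3,4-dimethoxyphenyl]-3-[3,4-dimethoxy-2,5-bis(methoxymethoxy)phenyl]propanoyl}-1,3-oxazolidin-2-one | O=C([C@@H](Cc1cc(OCOC)c(OC)c(OC)c1OCOC)c1cc(OCc2ccccc2)c(OC)c(OC)c1OCc1ccccc1)N1C(=O)OC[C@@H]1Cc1ccccc1
F8 | step 6 | (2S)-2-[2,5-bis(benzyloxy)-3,4-dimethoxyphenyl]-3-[3,4-dimethoxy-2,5-bis(methoxymethoxy)phenyl]propan-1-ol | OC[C@@H](Cc1cc(OCOC)c(OC)c(OC)c1OCOC)c1cc(OCc2ccccc2)c(OC)c(OC)c1OCc1ccccc1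
F0 | step 8 | none | none
F9 | step 4 | 1,4-bis(benzyloxy)-2,3-dimethoxy-5-(prop-2-en-1-yl)benzene | C=CCc1cc(OCc2ccccc2)c(OC)c(OC)c1OCc1ccccc1
F10 | step 4 | [2,5-bis(benzyloxy)-3,4-dimethoxyphenyl]acetaldehyde | O=CCc1cc(OCc2ccccc2)c(OC)c(OC)c1OCc1ccccc1
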